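## Structural features

The target is a C2-symmetric dimer of two benzofuran-3(2H)-one units (O1, C2, C3, C3a, C4 to C7, C7a) joined by a single C7–C7' biaryl bond. Each benzene ring is fully substituted: O1 on C7a, the C3 carbonyl on C3a, methoxy groups on C4 and C5, a free phenol on C6 and the biaryl bond on C7. The only stereocentres are C2 and C2', each a tertiary hemiketal carbon carrying CH3, OH, O1 and C3, both R; they lie in different rings, far apart, and cannot relay configuration to each other. The hemiketals are the fragile groups: next to the C3 ketone they can open to a 2-hydroxyaryl 1,2-diketone and close again, which would scramble C2. The tetraoxygenated benzene rings are also easily oxidised. The real difficulty is therefore not the small carbon skeleton but putting an acyl carbon on the last free position of a crowded, electron-rich ring, twice, and then setting and keeping two labile hemiketal centres. The biaryl bond and the ring oxygens at C4, C5 and C6 of each half are already present in ellagic acid, whose lactone carbonyl carbon sits where the fourth ring oxygen, O1, must go. The key step uses the fact that C3 is a single carbonyl carbon between the arene carbon C3a and the ketone-level carbon C2: C3 can come from carbon monoxide and C2, with its methyl group, from a 1-alkoxyvinyl metal, so that C3a–C3 and C3–C2 form in one palladium cycle per ring while C2 stays sp2 and prochiral.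

## Logic of the disconnections

19 ⇒ 18. The four O–H bonds at C6, C6', C2 and C2' are traced back to O–benzyl bonds. The reason is that the hemiketal should appear only in the last operation, under neutral conditions; as a benzyl ketal, C2 cannot epimerise. The gain is a configurationally stable precursor with one kind of protecting group. The demand is a hydrogenolysis that breaks only O–CH2 bonds, spares the C3 ketones and leaves the new hemiketals closed.

18 ⇒ 17. The bonds O1–C2 and O1'–C2' are cut. Each ketal carbon is the Markovnikov adduct of the C7a hydroxyl to a 2-benzyloxy enone, so the retro-addition turns C2 into an sp2 carbon. Both rings and both stereocentres disappear and an achiral precursor results. The demand is an enantioselective proton transfer and ring closure under control of a chiral acid at two independent sites, 5-exo in preference to 6-endo conjugate addition.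

17 ⇒ 15 + 16 + 7. The bonds C3a–C3 and C3–C2 and their primed counterparts are cut, four C–C bonds in all, which releases one molecule of 15, two molecules of 16 and two molecules of 7. C3 is a one-carbon carbonyl unit between an arene carbon and a vinyl carbon, which is the pattern of a carbonylative cross-coupling. The gain is large: a symmetrical diiodide, a gas and a two-carbon stannane. The demand is that insertion of 16 precedes vinyl transfer on both rings, that the free C7a hydroxyls stay out of the reaction, and that neither acid nor base touches the enol ethers.

15 ⇒ 14. The C3a–I and C3a'–I bonds are cut. C3a is the only unsubstituted ring carbon and is ortho to the free hydroxyl, so the position is not in doubt. The gain is the removal of the halogen. The demand is an iodination mild enough not to oxidise the electron-rich phenol.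

14 ⇒ 12 (through 13). The C7a–O bond is traced back to a C7a–CHO bond by a retro-Dakin step. The reason is that in 8 this ring carbon carries a carbonyl carbon, not an oxygen. The gain is the link to the natural biaryl. The demand is aryl migration in preference to hydride migration, and formate cleavage that leaves the benzyl ethers alone.

12 ⇒ 11 ⇒ 10 ⇒ 9 ⇒ 8. These are changes of functional groups only: CHO from CH2OH, the C6–O–benzyl bonds from free hydroxyls, the CH2OH and hydroxyl pairs from the two lactone C(=O)–O units, and four O–CH3 bonds from hydroxyls. The reason is that 8 holds the biaryl bond and three of the four ring oxygens of each half, with the lactone oxygen at the future C6 and the lactone carbonyl carbon at the future C7a. The gain is that no C–C bond has to be made on the arene. The demand is reduction of a poorly soluble bis-lactone and benzylation of hydroxyl on the ring in preference to benzylic hydroxyl. The benzylation must precede the oxidation because a free hydroxyl on the neighbouring ring would trap the aldehyde as a lactol.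

7 ⇒ 5 + 6. The C–Sn bond and one C–H bond are cut in a retro-hydrostannation. The gain is two simple partners. The demand is delivery of tin to the oxygen-bearing carbon of the alkyne.

5 ⇒ 1 + 2 (through 3 and 4). The O–C(sp) bond is cut; the two alkyne carbons come from 2 after addition of the alkoxide of 1 and twofold loss of chloride. The gain is that both partners are bulk chemicals. The demand is cold handling of a thermally labile ynol ether.

## Other disconnections considered

Alternative 1: The cut is C3–C3a and C3'–C3a', made on a precursor in which C2 already has its final configuration. The forward key step would be a twofold Parham cyclisation of the dibromide A2. In A2 each C7a oxygen carries a (2S,5S)-2-tert-butyl-5-methyl-4-oxo-1,3-dioxolan-5-yl group traced back to (S)-lactic acid A3. Bromine–lithium exchange with t-BuLi at low temperature would give two aryllithiums, each of which attacks the dioxolanone carbonyl on its own ring. An acidic quench would expel the acetal aldehyde and free the C2 hydroxyls, giving the 6,6'-di-O-benzyl ether A1 of the target; hydrogenolysis of the two aryl benzyl ethers would finish.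
- In its favour: the configuration comes from the chiral pool with a predictable sense, one operation forms the C–C bond and the ring, and no carbon monoxide, tin or new asymmetric catalysis is needed.
- Against it here: A2 requires a C7a–O–C2 bond to a fully substituted acetal-type carbon on a phenol with two ortho substituents. Both this bond formation and its selectivity trans to the tert-butyl group would have to be worked out. The hemiketal alkoxide released before the quench can open to the diketone phenoxide, and A1 then carries two free hemiketals through a further step. The configuration is thus exposed twice, whereas the chosen plan keeps it locked as a benzyl ketal until the last operation.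
- Comparison: both plans can start from 14 and both end at the bis-benzofuranone. Mechanistically, polar organolithium chemistry with a pyrophoric reagent in excess stands against a palladium cycle under carbon monoxide. In step count from 14 the two are equal (halogenation, etherification, cyclisation, hydrogenolysis against iodination, coupling, cyclisation, hydrogenolysis, each with a short side branch). In the source of chirality and in avoiding carbon monoxide and organotin waste, Alternative 1 is the better. It is the weaker in protecting the labile stereocentre and in precedent for the assembly of A2.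

Alternative 2: The cut is C3a–C7a and C3a'–C7a' of the two benzene rings, which are built and not bought. The forward key step would heat the 2,2'-linked bis(cyclobutenone) A5, in which each four-membered ring carries benzyloxy at its position 3 and methoxy plus 1-methoxyvinyl at its position 4. Electrocyclic opening gives a dienylketene, 6π closure of the vinyl terminus onto the ketene carbon forms C3a–C7a, and tautomerisation gives the biaryl diol A4, which is the same compound as 14.
- In its favour: the thermolysis needs no reagent, places every substituent unambiguously, and leaves the C7a hydroxyl free and the C6 oxygen benzylated without a protecting-group step.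
- Against it here: A5 has to be assembled from four-membered-ring building blocks by a coupling, a regioselective twofold addition of a 1-methoxyvinyl metal and O-methylation of two tertiary alkoxides, while the biaryl bond and six of the eight ring oxygens are at hand in 8. The alternative also stops at 14 and leaves the acylation at C3a and the stereocentres to be solved as in the chosen plan.
- Comparison: structurally it replaces steps 3 to 7 only and does not compete with the key step. Mechanistically a pericyclic cascade stands against functional-group changes on a natural biaryl. In step count it is expected to be equal at best to the five steps from 8 to 14. It is the better plan where other oxygen patterns or two different halves are wanted, because the pattern is programmed and not inherited, and it avoids LiAlH4 and the peracid.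

Alternative 3: The cut is O1–C2 and O1'–C2'. The forward key step treats 17 with a chiral binaphthyl phosphoric acid or its N-triflyl phosphoramide, which protonates each terminal CH2 and lets the C7a hydroxyl close onto C2, giving the tetra-O-benzyl compound A6, identical with 18.
- In its favour: it is the only one of the four disconnections that creates the stereocentres by catalysis, it closes both rings, and it needs no stoichiometric chiral material.
- Against it as the organising step: it forms no C–C bond, it leaves open how the acyl enol ether reaches the hexasubstituted ring, and its enantioselectivity on this substrate class is unproven.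
- Comparison: this is not a rival route, because the chosen plan uses exactly this closure as step 10, so the step count is identical. In complexity generated per step (two rings, two stereocentres) it is superior to the carbonylative coupling (four C–C bonds, no ring, no stereocentre), and its risk is higher. The carbonylative coupling is taken as the step that carries the strategy because it makes the achiral, cyclisation-ready precursor available in one operation from a diiodide.

Key step: step 9

Assumption: the 7,7' biaryl axis carries no descriptor in the target, so it is treated as stereochemically undefined and only C2 and C2' are controlled.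

## Steps

Step 1
Reactants: 1 benzyl alcohol; 2 trichloroethylene
Product: 5 benzyloxyethyne (benzyl ethynyl ether), via benzyl (E)-1,2-dichlorovinyl ether 3 (not isolated), via lithium benzyloxyethynide 4 (not isolated)
Conditions: KH, THF, 0 °C; 2, −50 °C to rt; n-BuLi (2.4 equiv), −78 to −40 °C; MeOH, −78 °C; kept as a cold solution
Reagents that add atoms: none
Why: The potassium alkoxide adds to trichloroethylene with loss of chloride to give the dichlorovinyl ether, and n-BuLi then effects dehydrochlorination and chlorine–lithium exchange to the alkynyllithium, which methanol protonates. This is the standard elimination route to terminal ynol ethers; 5 is kept cold because benzyl ynol ethers rearrange on warming.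

Step 2
Reactants: 5 benzyloxyethyne; 6 tributyltin hydride
Product: 7 tributyl(1-benzyloxyvinyl)stannane
Conditions: Pd(PPh3)4 (2 mol %), THF, 0 °C
Reagents that add atoms: none
Why: Palladium-catalysed syn hydrostannation of a 1-alkoxyalkyne places tin on the oxygen-bearing carbon of the polarised triple bond. The product is a 1,1-disubstituted alkene, so no alkene geometry arises.

Step 3
Reactants: 8 ellagic acid
Product: 9 3,3',4,4'-tetra-O-methylellagic acid
Conditions: MeI, K2CO3, DMF, 50 °C
Reagents that add atoms: iodomethane, CI
Why: Williamson methylation of the four free phenols; the lactone oxygens are not alkylated under these mild carbonate conditions.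

Step 4
Reactants: 9 3,3',4,4'-tetra-O-methylellagic acid
Product: 10 6,6'-bis(hydroxymethyl)-3,3',4,4'-tetramethoxybiphenyl-2,2'-diol
Conditions: LiAlH4, THF, reflux; then aq. potassium sodium tartrate
Reagents that add atoms: none
Why: Hydride reduction opens each biaryl lactone to a phenol and a benzylic alcohol, the usual result for dibenzopyranones with LiAlH4. The near-neutral work-up avoids acid-promoted closure of the benzylic alcohol onto the phenol of the other ring.

Step 5
Reactants: 10 6,6'-bis(hydroxymethyl)-3,3',4,4'-tetramethoxybiphenyl-2,2'-diol
Product: 11 [6,6'-bis(benzyloxy)-4,4',5,5'-tetramethoxybiphenyl-2,2'-diyl]dimethanol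
Conditions: BnBr (2.2 equiv), K2CO3, DMF, rt to 50 °C
Reagents that add atoms: benzyl bromide, BrCc1ccccc1
Why: Chemoselective Williamson benzylation, since carbonate deprotonates only the phenols. Capping them also prevents lactol formation with the aldehydes of the next step.

Step 6
Reactants: 11 [6,6'-bis(benzyloxy)-4,4',5,5'-tetramethoxybiphenyl-2,2'-diyl]dimethanol
Product: 12 6,6'-bis(benzyloxy)-4,4',5,5'-tetramethoxybiphenyl-2,2'-dicarbaldehyde
Conditions: MnO2 (excess), CH2Cl2, rt
Reagents that add atoms: none
Why: Activated MnO2 oxidises electron-rich benzylic alcohols to aldehydes and stops there.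

Step 7
Reactants: 12 6,6'-bis(benzyloxy)-4,4',5,5'-tetramethoxybiphenyl-2,2'-dicarbaldehyde
Product: 14 6,6'-bis(benzyloxy)-4,4',5,5'-tetramethoxybiphenyl-2,2'-diol, via bis(aryl formate) 13 (not isolated)
Conditions: mCPBA (2.5 equiv), CH2Cl2, 0 °C to rt; aq. NaHCO3 wash; K2CO3 (cat.), MeOH, rt
Reagents that add atoms: 3-chloroperbenzoic acid, OOC(=O)c1cccc(Cl)c1
Why: Baeyer–Villiger oxidation of the Dakin type: the electron-rich aryl group, para to a methoxy group, migrates in preference to hydride. Mild methanolysis of the aryl formate then frees the phenol that becomes O1.

Step 8
Reactants: 14 6,6'-bis(benzyloxy)-4,4',5,5'-tetramethoxybiphenyl-2,2'-diol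
Product: 15 6,6'-bis(benzyloxy)-3,3'-diiodo-4,4',5,5'-tetramethoxybiphenyl-2,2'-diol
Conditions: NIS (2.1 equiv), MeCN, 0 °C, dark
Reagents that add atoms: N-iodosuccinimide, O=C1CCC(=O)N1I
Why: Electrophilic aromatic iodination ortho to the free phenol. The carbon between OH and OMe is the only unsubstituted ring position, so the regiochemistry cannot vary.

Step 9
Reactants: 15 6,6'-bis(benzyloxy)-3,3'-diiodo-4,4',5,5'-tetramethoxybiphenyl-2,2'-diol; 16 carbon monoxide; 7 tributyl(1-benzyloxyvinyl)stannane
Product: 17 3,3'-bis(2-benzyloxyacryloyl)-6,6'-bis(benzyloxy)-4,4',5,5'-tetramethoxybiphenyl-2,2'-diol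
Conditions: Pd2(dba)3 (5 mol %), AsPh3 (40 mol %), CO (3 bar), 7 (3 equiv), THF, 60 °C, no base
Reagents that add atoms: carbon monoxide (second molecule of 16), [C-]#[O+]; tributyl(1-benzyloxyvinyl)stannane (second molecule of 7), C=C(OCc1ccccc1)[Sn](CCCC)(CCCC)CCCC
Why: Zerovalent palladium inserts into each C3a–I bond, CO coordinates and migrates to give an aroyl complex of divalent palladium, the 1-benzyloxyvinyl group passes from tin to palladium with loss of Bu3SnI, and reductive elimination forms C3–C2. The cycle runs once on each ring, so two molecules of 16 and two molecules of 7 are consumed per molecule of 15 and C3a–C3, C3–C2, C3a'–C3' and C3'–C2' are formed. The closest known reaction type is the carbonylative Stille ketone synthesis from aryl iodides and vinyl or 1-alkoxyvinyl stannanes. No ring is closed and no stereocentre is created: C2 and C2' stay sp2 and prochiral, masked as enol ethers at the ketone oxidation level, so a free 1,2-diketone never appears. The step needs the carbonylative channel to beat direct aryl–vinyl coupling; the two ortho oxygen substituents on the aryl palladium intermediate should slow transmetalation more than CO insertion, and the CO pressure and the weakly donating AsPh3 work in the same direction. It also needs the C7a phenols to stay out of the reaction: without base they are poor nucleophiles toward the aroyl palladium species, an ester with the phenol of the same ring or of the other ring would need an impossibly strained ring, and after coupling each hydroxyl is held in a hydrogen bond to the new C3 carbonyl. The site cannot vary because iodine occupies the only position that was free, and the excess of 7 covers slow protodestannylation by the phenolic protons.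

Step 10
Reactants: 17 3,3'-bis(2-benzyloxyacryloyl)-6,6'-bis(benzyloxy)-4,4',5,5'-tetramethoxybiphenyl-2,2'-diol
Product: 18 (2R,2'R)-2,2',6,6'-tetrakis(benzyloxy)-4,4',5,5'-tetramethoxy-2,2'-dimethyl-[7,7'-bibenzofuran]-3,3'(2H,2'H)-dione
Conditions: 3,3'-bis(2,4,6-triisopropylphenyl)-1,1'-binaphthyl-2,2'-diyl N-triflylphosphoramide (10 mol %, enantiomer chosen for the 2R,2'R configuration), toluene, 4 Å MS, −40 to −20 °C
Reagents that add atoms: none
Why: Proposed new method: the strong chiral acid should protonate the terminal CH2 of each 2-benzyloxy enone to a contact ion pair of the oxocarbenium ion at C2 and the chiral phosphoramide anion, and the C7a hydroxyl then attacks C2 in a 5-exo-trig closure on the face left open by the 2,4,6-triisopropylphenyl groups, so that the catalyst alone sets C2 and C2', independently, as R (a first run shows which catalyst enantiomer gives this sense). The closest known reaction type is the chiral phosphoric acid catalysed asymmetric addition of hydroxyl groups to enol ethers in acetalisation and spiroketalisation, which has not been shown for phenols adding to 2-alkoxy enones. The adjacent carbonyl that makes protonation harder should also keep the product ketal from ionising again, so the kinetic configuration should persist, and because two centres are set, an error at one of them should end up mainly in a separable diastereomer and not in the enantiomer.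

Step 11
Reactants: 18 (2R,2'R)-2,2',6,6'-tetrakis(benzyloxy)-4,4',5,5'-tetramethoxy-2,2'-dimethyl-[7,7'-bibenzofuran]-3,3'(2H,2'H)-dione
Product: 19 (2R,2'R)-2,2',6,6'-tetrahydroxy-4,4',5,5'-tetramethoxy-2,2'-dimethyl-[7,7'-bibenzofuran]-3,3'(2H,2'H)-dione
Conditions: H2 (1 atm), 10% Pd/C, EtOAc, rt
Reagents that add atoms: none
Why: Heterogeneous hydrogenolysis breaks only the four O–CH2Ph bonds, so the C2–O bonds and with them the (2R,2'R) configuration are untouched. A neutral, aprotic medium is used so that the freed hemiketals are not opened to the diketone, and the C3 ketones, being vinylogous esters of an electron-rich ring, should resist reduction.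

## Compound list

1 | benzyl alcohol | OCc1ccccc1 | starting material
2 | trichloroethylene | ClC=C(Cl)Cl | starting material
3 | benzyl (E)-1,2-dichlorovinyl ether | Cl/C=C(/Cl)OCc1ccccc1 | intermediate
4 | lithium benzyloxyethynide | [Li]C#COCc1ccccc1 | intermediate
5 | benzyloxyethyne (benzyl ethynyl ether) | C#COCc1ccccc1 | intermediate
6 | tributyltin hydride | CCCC[SnH](CCCC)CCCC | starting material
7 | tributyl(1-benzyloxyvinyl)stannane | C=C(OCc1ccccc1)[Sn](CCCC)(CCCC)CCCC | intermediate
8 | ellagic acid | O=C1Oc2c(O)c(O)cc3C(=O)Oc4c(O)c(O)cc1c4c23 | starting material
9 | 3,3',4,4'-tetra-O-methylellagic acid | O=C1Oc2c(OC)c(OC)cc3C(=O)Oc4c(OC)c(OC)cc1c4c23 | intermediate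
10 | 6,6'-bis(hydroxymethyl)-3,3',4,4'-tetramethoxybiphenyl-2,2'-diol | COc1cc(CO)c(-c2c(CO)cc(OC)c(OC)c2O)c(O)c1OC | intermediate
11 | [6,6'-bis(benzyloxy)-4,4',5,5'-tetramethoxybiphenyl-2,2'-diyl]dimethanol | COc1cc(CO)c(-c2c(CO)cc(OC)c(OC)c2OCc2ccccc2)c(OCc2ccccc2)c1OC | intermediate
12 | 6,6'-bis(benzyloxy)-4,4',5,5'-tetramethoxybiphenyl-2,2'-dicarbaldehyde | COc1cc(C=O)c(-c2c(C=O)cc(OC)c(OC)c2OCc2ccccc2)c(OCc2ccccc2)c1OC | intermediate
13 | 6,6'-bis(benzyloxy)-4,4',5,5'-tetramethoxybiphenyl-2,2'-diyl diformate | O=COc1cc(OC)c(OC)c(OCc2ccccc2)c1-c1c(OC=O)cc(OC)c(OC)c1OCc1ccccc1 | intermediate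
14 | 6,6'-bis(benzyloxy)-4,4',5,5'-tetramethoxybiphenyl-2,2'-diol | Oc1cc(OC)c(OC)c(OCc2ccccc2)c1-c1c(O)cc(OC)c(OC)c1OCc1ccccc1 | intermediate
15 | 6,6'-bis(benzyloxy)-3,3'-diiodo-4,4',5,5'-tetramethoxybiphenyl-2,2'-diol | COc1c(OCc2ccccc2)c(-c2c(OCc3ccccc3)c(OC)c(OC)c(I)c2O)c(O)c(I)c1OC | intermediate
16 | carbon monoxide | [C-]#[O+] | starting material
17 | 3,3'-bis(2-benzyloxyacryloyl)-6,6'-bis(benzyloxy)-4,4',5,5'-tetramethoxybiphenyl-2,2'-diol | COc1c(OCc2ccccc2)c(-c2c(OCc3ccccc3)c(OC)c(OC)c(C(=O)C(=C)OCc3ccccc3)c2O)c(O)c(C(=O)C(=C)OCc2ccccc2)c1OC | intermediate
18 | (2R,2'R)-2,2',6,6'-tetrakis(benzyloxy)-4,4',5,5'-tetramethoxy-2,2'-dimethyl-[7,7'-bibenzofuran]-3,3'(2H,2'H)-dione | COc1c(OCc4ccccc4)c(-c2c(OCc4ccccc4)c(OC)c(OC)c3c2O[C@@](C)(OCc4ccccc4)C3=O)c2c(c1OC)C(=O)[C@](C)(OCc4ccccc4)O2 | intermediate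
19 | (2R,2'R)-2,2',6,6'-tetrahydroxy-4,4',5,5'-tetramethoxy-2,2'-dimethyl-[7,7'-bibenzofuran]-3,3'(2H,2'H)-dione | COc1c(O)c(-c2c(O)c(OC)c(OC)c3c2O[C@@](C)(O)C3=O)c2c(c1OC)C(=O)[C@](C)(O)O2 | target

## Step count and least certain steps

Total step count: 11. Longest linear sequence: 9 steps (steps 3 to 11, from 8 to 19); the stannane branch (steps 1 and 2) joins at step 9.

Step 10 (Proposed new method). The most likely failure is poor facial selectivity, because ring closure within the short-lived ion pair, or a background closure by adventitious acid, may outrun the organised pathway. A second possibility is competing 6-endo conjugate addition of the phenol to the carbonyl-activated CH2 terminus. The fallback uses known chemistry and replaces asymmetric catalysis by resolution at the stable ketal stage. It sets out from 17, which is closed with an achiral acid (pyridinium p-toluenesulfonate, CH2Cl2, 4 Å MS, 0 °C), the ordinary acid-catalysed addition of a hydroxyl group to an enol ether. This should give 18 together with its enantiomer, (2S,2'S)-2,2',6,6'-tetrakis(benzyloxy)-4,4',5,5'-tetramethoxy-2,2'-dimethyl-[7,7'-bibenzofuran]-3,3'(2H,2'H)-dione F1, and the (2R,2'S) diastereomer of the same constitution F2. F2 would be removed on silica and 18 separated from F1 by preparative chromatography on a chiral stationary phase. The ketals, unlike the hemiketals, cannot epimerise, so the resolution should hold, and the route is rejoined at 18.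

Step 9 (key step). The likely failures are direct aryl–vinyl coupling without CO insertion, stalling after the first coupling because the mono-acylated intermediate is more hindered, consumption of 7 by protodestannylation, and premature closure of a phenol onto the new enone at 60 °C. The fallback takes C3 from formaldehyde and not from carbon monoxide and sets out from 14. Ortho-formylation with MgCl2, Et3N and paraformaldehyde (THF, reflux) at the only free ring position should give 6,6'-bis(benzyloxy)-2,2'-dihydroxy-4,4',5,5'-tetramethoxybiphenyl-3,3'-dicarbaldehyde F3. Addition of 1-benzyloxyvinyllithium, made from 7 and n-BuLi in THF at −78 °C and used in excess to absorb the phenolic protons, should give 3,3'-bis(2-benzyloxy-1-hydroxyprop-2-en-1-yl)-6,6'-bis(benzyloxy)-4,4',5,5'-tetramethoxybiphenyl-2,2'-diol F4 as a mixture of carbinol epimers, which is of no consequence. MnO2 in CH2Cl2 then oxidises the benzylic and allylic carbinols, and the route is rejoined at 17 without passing through 15.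

Step 11. The likely failure is loss of configuration at C2 by reversible opening of the freed hemiketal to the hydroxyaryl diketone on the catalyst surface, made worse if the hindered ketal benzyl ethers cleave slowly and the exposure is long; reduction of the C3 carbonyl or of the opened diketone is the second concern. The fallback keeps the hemiketal oxygen masked while palladium and a hydride source are present. It sets out from 18, which is treated with Et3SiH, PdCl2 and Et3N in CH2Cl2 so that each benzyl group is exchanged for a triethylsilyl group. The product is 2,2',6,6'-tetrakis(triethylsilyloxy)-4,4',5,5'-tetramethoxy-2,2'-dimethyl-[7,7'-bibenzofuran]-3,3'(2H,2'H)-dione F5, with the spatial arrangement of 18 at C2 and C2'; it is named (2S,2'S) only because silicon outranks carbon in the sequence rule. The silyl groups are then removed with HF·pyridine buffered with pyridine in THF at −20 °C, a fast, non-reducing step, and the route is rejoined at 19.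

Step 4. The likely failure is incomplete reduction because 9 is very poorly soluble, or closure of a benzylic alcohol of 10 onto the phenol of the other ring if the work-up turns acidic. The fallback reverses the order of reduction and benzylation and sets out from 9. Ring-opening alkylation with KOH and BnBr in DMSO should give the soluble dibenzyl 6,6'-bis(benzyloxy)-4,4',5,5'-tetramethoxybiphenyl-2,2'-dicarboxylate F6, in which the lactone oxygens are already benzylated. LiAlH4 in THF at 0 °C then reduces the two esters, and the route is rejoined at 11 without passing through 10.

## Further compounds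

F1 | step 10 | (2S,2'S)-2,2',6,6'-tetrakis(benzyloxy)-4,4',5,5'-tetramethoxy-2,2'-dimethyl-[7,7'-bibenzofuran]-3,3'(2H,2'H)-dione | COc1c(OCc4ccccc4)c(-c2c(OCc4ccccc4)c(OC)c(OC)c3c2O[C@](C)(OCc4ccccc4)C3=O)c2c(c1OC)C(=O)[C@@](C)(OCc4ccccc4)O2
F2 | step 10 | (2R,2'S)-2,2',6,6'-tetrakis(benzyloxy)-4,4',5,5'-tetramethoxy-2,2'-dimethyl-[7,7'-bibenzofuran]-3,3'(2H,2'H)-dione | COc1c(OCc4ccccc4)c(-c2c(OCc4ccccc4)c(OC)c(OC)c3c2O[C@@](C)(OCc4ccccc4)C3=O)c2c(c1OC)C(=O)[C@@](C)(OCc4ccccc4)O2
F3 | step 9 | 6,6'-bis(benzyloxy)-2,2'-dihydroxy-4,4',5,5'-tetramethoxybiphenyl-3,3'-dicarbaldehyde | COc1c(OCc2ccccc2)c(-c2c(OCc3ccccc3)c(OC)c(OC)c(C=O)c2O)c(O)c(C=O)c1OC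
F4 | step 9 | 3,3'-bis(2-benzyloxy-1-hydroxyprop-2-en-1-yl)-6,6'-bis(benzyloxy)-4,4',5,5'-tetramethoxybiphenyl-2,2'-diol (mixture of carbinol epimers) | COc1c(OCc2ccccc2)c(-c2c(OCc3ccccc3)c(OC)c(OC)c(C(O)C(=C)OCc3ccccc3)c2O)c(O)c(C(O)C(=C)OCc2ccccc2)c1OC
F5 | step 11 | (2S,2'S)-2,2',6,6'-tetrakis(triethylsilyloxy)-4,4',5,5'-tetramethoxy-2,2'-dimethyl-[7,7'-bibenzofuran]-3,3'(2H,2'H)-dione (same spatial arrangement as 18) | COc1c(O[Si](CC)(CC)CC)c(-c2c(O[Si](CC)(CC)CC)c(OC)c(OC)c3c2O[C@@](C)(O[Si](CC)(CC)CC)C3=O)c2c(c1OC)C(=O)[C@](C)(O[Si](CC)(CC)CC)O2
F6 | step 4 | dibenzyl 6,6'-bis(benzyloxy)-4,4',5,5'-tetramethoxybiphenyl-2,2'-dicarboxylate | COc1cc(C(=O)OCc2ccccc2)c(-c2c(C(=O)OCc3ccccc3)cc(OC)c(OC)c2OCc2ccccc2)c(OCc2ccccc2)c1OC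
A1 | alternative 1 | (2R,2'R)-6,6'-bis(benzyloxy)-2,2'-dihydroxy-4,4',5,5'-tetramethoxy-2,2'-dimethyl-[7,7'-bibenzofuran]-3,3'(2H,2'H)-dione | COc1c(OCc4ccccc4)c(-c2c(OCc4ccccc4)c(OC)c(OC)c3c2O[C@@](C)(O)C3=O)c2c(c1OC)C(=O)[C@](C)(O)O2
A2 | alternative 1 | 5,5'-{[6,6'-bis(benzyloxy)-3,3'-dibromo-4,4',5,5'-tetramethoxybiphenyl-2,2'-diyl]bis(oxy)}bis[(2S,5S)-2-tert-butyl-5-methyl-1,3-dioxolan-4-one] | COc1c(OCc2ccccc2)c(-c2c(OCc3ccccc3)c(OC)c(OC)c(Br)c2O[C@@]2(C)O[C@H](C(C)(C)C)OC2=O)c(O[C@@]2(C)O[C@H](C(C)(C)C)OC2=O)c(Br)c1OC
A3 | alternative 1 | (S)-lactic acid | C[C@H](O)C(O)=O
A4 | alternative 2 | 6,6'-bis(benzyloxy)-4,4',5,5'-tetramethoxybiphenyl-2,2'-diol (identical with 14) | Oc1cc(OC)c(OC)c(OCc2ccccc2)c1-c1c(O)cc(OC)c(OC)c1OCc1ccccc1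
A5 | alternative 2 | 2,2'-linked bis[3-benzyloxy-4-methoxy-4-(1-methoxyvinyl)cyclobut-2-en-1-one] (mixture of epimers at the two quaternary carbons) | O=C1C(=C(OCc2ccccc2)C1(OC)C(=C)OC)C1=C(OCc2ccccc2)C(OC)(C(=C)OC)C1=O
A6 | alternative 3 | (2R,2'R)-2,2',6,6'-tetrakis(benzyloxy)-4,4',5,5'-tetramethoxy-2,2'-dimethyl-[7,7'-bibenzofuran]-3,3'(2H,2'H)-dione (identical with 18) | COc1c(OCc4ccccc4)c(-c2c(OCc4ccccc4)c(OC)c(OC)c3c2O[C@@](C)(OCc4ccccc4)C3=O)c2c(c1OC)C(=O)[C@](C)(OCc4ccccc4)O2
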